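## Structural features

The target is a flavone: a benzene ring A fused to a 4-pyranone ring C (4H-chromen-4-one), with a 3,4-dihydroxyphenyl ring B attached at C2. Ring A carries three neighbouring oxygens at C5, C6 and C7, and only the middle one, O6, bears the sulfate; O5, O7 and both ring B oxygens are free phenols. There is no stereocentre, so the whole problem is one of position: which of five phenolic oxygens carries sulfur, and in which sense ring C is fused to the oxygenated ring A (5,6,7 against 5,7,8). The aryl sulfate monoester is cleaved by acid, the anions of the ring A triol and of the ring B catechol are oxidised by air, and the pyranone enone can be opened by strong hydroxide or over-reduced. The real difficulty is that O6 is the most hindered and least acidic ring A oxygen, so a direct sulfation would be expected to go to O7. The key step uses exactly this order: O7 (para to C4a, conjugated with the C4 carbonyl) is the most acidic hydroxyl and the best leaving group, O5 is held in a hydrogen bond to the C4 carbonyl, and O6 is the poorest leaving group. A sulfur atom bridged between O6 and O7 can therefore later be detached from O7 alone.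

## Logic of the disconnections

18 back to 16 (through 17). The two benzyl C–O bonds on ring B are cut. Benzyl is chosen because neutral hydrogenolysis leaves an aryl sulfate alone and because the group survives every acid and base used earlier. It also keeps the ring B catechol out of reach of 13 in step 7. The forward step must not saturate C2=C3 and must stay free of acid while the sulfate is present.

16 back to 15. The O7–S bond is re-formed on paper, which turns the monosulfate into the 6,7-cyclic sulfate. The question of how to sulfate O6 beside O7 and O5 becomes the easier question of which S–O bond of a diester breaks. The forward step needs attack of aqueous base at sulfur only, and departure of O7, not O6.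

15 back to 12 and 13. Both S–O bonds (O6–S and O7–S) are cut, removing the only ring that does not belong to the flavone. The sulfur then comes from one small electrophile with two leaving groups, and ring A needs no differential protection. The demand is that 13 is taken up once, by O7 first, that the second substitution is the intramolecular one from O6, and that O5 stays out.

12 back to 9. The O1–C2 bond of ring C is cut together with the four acetal C–O bonds on ring A. The 1,3-diketone is the classical flavone precursor and divides the molecule into two aryl halves. Ring A has an oxygen on both carbons next to C4a, so closure could use either one. In 9 the oxygen meant to become O1 therefore carries the oxanyl acetal, and the others carry the more slowly cleaved MOM groups. The forward step must unmask that oxygen, close and dehydrate before the MOM group on the future O5 is lost.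

9 back to 7 and 8. The C2–C3 bond (flavone numbering) is cut, a crossed Claisen condensation of a methyl ketone with a non-enolisable ester. This separates ring A (7) from ring B (8), and 8 can be bought. The forward step needs C-acylation of a hindered enolate and excess base, because the product is the stronger acid.

7 back to 5. The C4a–C4 bond is cut; the acetyl group enters through the aryllithium 6. In 5 the only two ring hydrogens are equivalent and each lies between two acetal oxygens, so metalation has one possible site. A free ortho-hydroxyl is deliberately not carried through this part. It would interfere with metalation, and in an aldehyde–aldol–oxidation variant it would expose an electron-rich ortho-hydroxybenzylic alcohol to the oxidant. The demand is that addition to the acyl donor beats proton transfer from its methyl group.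

5 back to 4. The acetal C–O bond at the future O1 is cut. This marks one oxygen as different from the other three at the cost of one simple step.

4 back to 2. The aryl C–O bond of the phenol is traced back to the aryl C–CHO bond (oxygen insertion). The aldehyde carbon of 1 thus serves only as a placeholder for O1, which gives the 1,2,3,5-tetraoxygenated ring from a symmetric precursor. The forward step needs aryl migration, not hydride migration.

2 back to 1. The three MOM O–CH2 bonds are cut. 1 is commercial and already has the three adjacent oxygens.

## Other disconnections considered

Alternative 1: The cut goes through the junction of rings A and C, at C8a–O1 and C4a–C4. In the forward step a fluoride source would release an aryne from the ortho-silylaryl triflate A2. The carboxylate oxygen of the arylpropiolic acid A3 would add at C8a, the aryne carbon remote from the C5 benzyloxy group. The aryl anion at C4a would then take over the acyl group, giving the ortho-hydroxyaryl ynone A1 without closing a ring; ring C would follow by 6-endo addition of the new phenol to the ynone.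
- In its favour: two skeletal bonds form in one mild, convergent operation, and the sense of addition is set by a single substituent.
- In its favour, and better than the chosen plan: A1 already tells the three ring A oxygens apart (benzyl on O5 and O7, MOM on O6). The sulfate could then be placed by removing one acetal and sulfating the only free hydroxyl with an SO3–amine complex, so its position would rest on protecting groups and precedented sulfation, not on an untested choice between two S–O bonds.
- Against it: A2 is a benzene with five different substituents, and making it would probably take more steps than the whole chosen route to 12.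
- Against it: the aryne is electron-rich and flanked on one side; arylpropiolic acids lose CO2 easily under basic fluoride conditions; simple O-arylation without acyl shift and 5-exo closure to an aurone are plausible side paths.
- Structure: both plans give the 5,6,7 orientation; the alternative fixes O6 by construction, the chosen plan by reactivity.
- Mechanism: aryne insertion into a carboxylic acid C–O bond is known for simple partners, so it stands on firmer ground than step 7, although not for an aryne this substituted.
- Step economy: the chosen plan is clearly shorter. After A1 there remain cyclisation, acetal removal, sulfation and fourfold hydrogenolysis, and the long preparation of A2 comes before it. The final hydrogenolysis beside a sulfate is an equal risk in both.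

Alternative 2: The cut is the C4a–C5 bond, so ring A is made last from a chain on a preformed pyranone ring C. In the forward step Mg(OMe)2 would form the magnesium dienolate of the keto ester A5. C4a would attack the ester carbonyl with loss of methoxide, and the new six-membered ring would aromatise by tautomerism to A4, which has O5 and O7 free and O6 as the MOM ether.
- In its favour: the design follows polyketide folding, needs no aromatic substitution, oxygen insertion or metalation, and the chain dictates where O6 sits. In the certainty of the oxygen pattern it is the equal of the chosen plan.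
- Against it: A5 is a sensitive polycarbonyl compound, and its assembly would be longer and less controllable than the sequence 1 to 9.
- Against it: the dienolate of a 2-alkylpyranone carries its charge mainly on C8 and on the C4 oxygen. Closure may therefore pass through an opened polyketone and an acylphloroglucinol, which could re-close ring C on either ortho oxygen and give the 8-MOM isomer as well.
- Against it: A4 does not solve the sulfation problem. Its pattern (O6 masked, O5 and O7 free) is the inverse of what classical sulfation needs, and removing the acetal from A4 gives 12. The alternative would thus join the chosen route before step 7, with all the risk of steps 7 and 8 still ahead.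
- Structure: building ring A from an open chain is elegant.
- Mechanism: the Claisen closure is a known type but ambiguous here.
- Step economy: it offers no gain.

Alternative 3: The cut is the C2=C3 bond of ring C. In the forward step the stabilised acyl ylide carbon (C3) of A7 would attack the carbonyl of the aryl ester on O1 (the future C2). Loss of the phosphine oxide from the oxaphosphetane would form C2=C3 and close ring C, giving A6.
- In its favour, and better than step 6: the closure is thermal and neutral, and the ester sits on a defined oxygen, so the orientation of ring C cannot scramble. Step 6 depends on relative rates.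
- In its favour, and better in certainty: A6 has O6 alone as the MOM ether, so the sulfation site is again fixed by protecting groups, and every step is of a known type.
- Against it: A7 requires an ortho-hydroxy acetophenone with three differently protected oxygens in defined positions and an activated α-carbon, which means a long linear sequence of selective protections.
- Against it: an electron-rich aroyl ester is a poor electrophile for an ester Wittig reaction, and the reaction produces a stoichiometric amount of phosphine oxide.
- Against it: after A6 there are still acetal removal, sulfation of a hydroxyl flanked by two benzyloxy groups, and hydrogenolysis of four benzyl ethers beside the sulfate (two in the chosen plan, a slight advantage for the latter).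
- Structure: both reach the same flavone skeleton and face the same final hydrogenolysis beside a sulfate.
- Mechanism: the alternative is fully precedented, whereas the chosen plan has one unproven step.
- Step economy: the chosen plan is shorter by several steps.

Key step: step 7

Assumption: the target is drawn as the free hydrogen sulfate; aryl hydrogen sulfates are strong acids normally kept as alkali salts, so the route is led to the sodium salt 17 and the acid form 18 is released cold as the last operation of step 9.

## Steps

Step 1
Reactants: 1 3,4,5-trihydroxybenzaldehyde
Product: 2 3,4,5-tris(methoxymethoxy)benzaldehyde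
Conditions: MOMCl (4.0 equiv), iPr2NEt (5.0 equiv), DMF, 0 °C to rt, N2
Reagents that add atoms: chloromethyl methyl ether, COCCl
Why: Base-mediated O-alkylation of all three phenols by the α-chloro ether; the excess drives the hindered middle oxygen to react as well, and the aldehyde is untouched.

Step 2
Reactants: 2 3,4,5-tris(methoxymethoxy)benzaldehyde
Product: 4 3,4,5-tris(methoxymethoxy)phenol, via aryl formate 3 (not isolated)
Conditions: mCPBA (1.3 equiv), CH2Cl2, 0 °C to rt; aqueous wash; then K2CO3 (cat.), MeOH, rt
Reagents that add atoms: meta-chloroperbenzoic acid, O=C(OO)c1cccc(Cl)c1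
Why: Baeyer–Villiger oxidation of an electron-rich benzaldehyde (the Dakin-type change of ArCHO into ArOH): the three alkoxy groups make aryl migration faster than hydride migration, so formate 3 forms and is cleaved by base-catalysed methanolysis. The acetals should tolerate the weakly acidic peracid in CH2Cl2.

Step 3
Reactants: 4 3,4,5-tris(methoxymethoxy)phenol
Product: 5 2-[3,4,5-tris(methoxymethoxy)phenoxy]oxane (racemic)
Conditions: 3,4-dihydro-2H-pyran (1.5 equiv), PPTS (0.1 equiv), CH2Cl2, rt
Reagents that add atoms: 3,4-dihydro-2H-pyran, C1=COCCC1
Why: Acid-catalysed addition of the phenol to the enol ether (tetrahydropyranylation) in an aprotic medium that leaves the MOM ethers alone. The oxygen that will become O1 is thereby marked with the most acid-labile acetal; the new acetal carbon is racemic and is removed in step 6.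

Step 4
Reactants: 5 2-[3,4,5-tris(methoxymethoxy)phenoxy]oxane
Product: 7 1-[2,3,4-tris(methoxymethoxy)-6-(oxan-2-yloxy)phenyl]ethan-1-one (racemic), via aryllithium 6 (not isolated)
Conditions: n-BuLi (1.2 equiv), THF, 0 °C, 1 h; then MeC(O)N(OMe)Me (1.5 equiv), −78 °C to 0 °C; H2O quench
Reagents that add atoms: N-methoxy-N-methylacetamide, CC(=O)N(C)OC
Why: Directed ortho-metalation followed by Weinreb ketone synthesis: the two ring hydrogens are equivalent and each lies between two acetal oxygens that bind lithium together, so 6 can form at one position only. The chelated tetrahedral adduct of the N-methoxy amide should persist until the quench, which prevents a second addition.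

Step 5
Reactants: 7 1-[2,3,4-tris(methoxymethoxy)-6-(oxan-2-yloxy)phenyl]ethan-1-one; 8 methyl 3,4-bis(benzyloxy)benzoate
Product: 9 1-[3,4-bis(benzyloxy)phenyl]-3-[2,3,4-tris(methoxymethoxy)-6-(oxan-2-yloxy)phenyl]propane-1,3-dione (racemic)
Conditions: NaH (3.0 equiv), THF, 0 °C to 65 °C; then AcOH to pH about 6, 0 °C
Reagents that add atoms: none
Why: Crossed Claisen condensation: the sodium enolate of the methyl ketone is acylated at carbon by the non-enolisable aryl ester, and deprotonation of the 1,3-diketone makes the step irreversible. Acetals and benzyl ethers are inert to NaH, and the buffered quench keeps the oxanyl acetal.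

Step 6
Reactants: 9 1-[3,4-bis(benzyloxy)phenyl]-3-[2,3,4-tris(methoxymethoxy)-6-(oxan-2-yloxy)phenyl]propane-1,3-dione
Product: 12 2-[3,4-bis(benzyloxy)phenyl]-5,6,7-trihydroxy-4H-chromen-4-one, via phenol diketone 10 (not isolated), via tris-MOM flavone 11 (not isolated)
Conditions: HCl (2 M), degassed MeOH–THF, 0 °C to rt, 2 h; then 55 °C
Reagents that add atoms: none
Why: Acid cascade ending in the classical cyclodehydration of an ortho-hydroxyaryl 1,3-diketone to a flavone: the oxanyl acetal is exchanged by methanol far faster than the MOM ethers, the single free hydroxyl adds to the ring B ketone, and the 2-hydroxyflavanone loses water to 11 while O5 is still protected, which fixes the 5,6,7 orientation. Warming then removes the three MOM groups by methanolysis; the benzyl ethers and the finished pyranone should be stable.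

Step 7
Reactants: 12 2-[3,4-bis(benzyloxy)phenyl]-5,6,7-trihydroxy-4H-chromen-4-one; 13 sulfuryl fluoride
Product: 15 3',4'-bis(benzyloxy)-5-hydroxyflavone 6,7-cyclic sulfate, via 7-fluorosulfate 14 (not isolated)
Conditions: SO2F2 (1.05 equiv, standardised solution in MeCN, closed flask), Et3N (2.2 equiv, added slowly last), degassed CH2Cl2–MeCN (dilute), −20 °C to rt, Ar; anhydrous work-up (short pad of dry SiO2), used at once
Reagents that add atoms: sulfuryl fluoride (13), O=S(=O)(F)F
Why: Proposed new method: the step rests on exchange of fluoride for phenoxide at hexavalent sulfur, whose closest known form is the conversion of simple catechols into benzo-1,3,2-dioxathiole 2,2-dioxides with SO2F2 or SO2Cl2 and base; it has not been shown on the vicinal triol of a flavone, where one pair of oxygens must be chosen. Et3N should ionise the 7-hydroxyl first, because its phenoxide is conjugated with the C4 carbonyl like a vinylogous carboxylate, and this phenoxide attacks 13 with loss of fluoride to give 14. The neighbouring 6-phenoxide then displaces the second fluoride at the same sulfur; the ring (O6, C6, C7, O7, S) closes by exo attack on tetrahedral sulfur with the leaving fluoride outside the new five-membered ring, a 5-exo closure that is intramolecular and so should outrun any second intermolecular sulfonylation. No stereocentre is created. Three selectivities are needed: one sulfur per molecule, no sulfonylation of O5, and no sulfate bridge between two molecules. They are secured respectively by using close to one equivalent of 13 with slow addition of the base, by the hydrogen bond from the 5-hydroxyl to the C4 carbonyl (which lowers its acidity and nucleophilicity), and by dilution together with the speed of the 5-exo closure. Should some 5,6-bridged isomer form, it would still lead to the same 6-sulfate in step 8, because O5 is a better leaving group than O6. Air is excluded because the anion of the 5,6,7-triol is easily oxidised.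

Step 8
Reactants: 15 3',4'-bis(benzyloxy)-5-hydroxyflavone 6,7-cyclic sulfate
Product: 16 sodium 2-[3,4-bis(benzyloxy)phenyl]-5,7-dihydroxy-4-oxo-4H-chromen-6-yl sulfate
Conditions: NaOH (1.0 equiv, 0.1 M aq, slow addition), THF–H2O, 0 °C
Reagents that add atoms: sodium hydroxide, [Na+].[OH-]
Why: Hydrolysis of a strained aryl cyclic sulfate at sulfur, as known for catechol cyclic sulfates: hydroxide adds to sulfur and the adduct expels the better leaving group, the 7-phenoxide stabilised by conjugation with the C4 carbonyl, so the sulfur stays on O6. The monoester anion is inert to further hydroxide, and one equivalent of base at 0 °C should spare the pyranone ring.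

Step 9
Reactants: 16 sodium 2-[3,4-bis(benzyloxy)phenyl]-5,7-dihydroxy-4-oxo-4H-chromen-6-yl sulfate
Product: 18 target, via target sodium salt 17 (not isolated)
Conditions: H2 (1 atm), 10% Pd/C, THF–MeOH–H2O, rt; filtration through diatomaceous earth; then HCl (1.0 equiv, 0.1 M aq), 0 °C, reversed-phase (C18) desalting, freeze-drying
Reagents that add atoms: none
Why: Catalytic hydrogenolysis of the two benzyl aryl ethers on palladium metal under neutral conditions, which the aryl sulfate monoanion tolerates; the C2=C3 bond of a flavone is a vinylogous ester and is expected to be reduced much more slowly at 1 atm. One equivalent of HCl in the cold then converts 17 into the hydrogen sulfate 18, which is best kept as 17 and acidified shortly before use.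

## Compound list

1 | 3,4,5-trihydroxybenzaldehyde | O=Cc1cc(O)c(O)c(O)c1 | starting material
2 | 3,4,5-tris(methoxymethoxy)benzaldehyde | COCOc1cc(C=O)cc(OCOC)c1OCOC | intermediate
3 | 3,4,5-tris(methoxymethoxy)phenyl formate | COCOc1cc(OC=O)cc(OCOC)c1OCOC | intermediate (not isolated)
4 | 3,4,5-tris(methoxymethoxy)phenol | COCOc1cc(O)cc(OCOC)c1OCOC | intermediate
5 | 2-[3,4,5-tris(methoxymethoxy)phenoxy]oxane (racemic) | COCOc1cc(OC2CCCCO2)cc(OCOC)c1OCOC | intermediate
6 | [2,3,4-tris(methoxymethoxy)-6-(oxan-2-yloxy)phenyl]lithium (racemic) | [Li]c1c(OC2CCCCO2)cc(OCOC)c(OCOC)c1OCOC | intermediate (not isolated)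
7 | 1-[2,3,4-tris(methoxymethoxy)-6-(oxan-2-yloxy)phenyl]ethan-1-one (racemic) | CC(=O)c1c(OC2CCCCO2)cc(OCOC)c(OCOC)c1OCOC | intermediate
8 | methyl 3,4-bis(benzyloxy)benzoate | COC(=O)c1ccc(OCc2ccccc2)c(OCc2ccccc2)c1 | starting material
9 | 1-[3,4-bis(benzyloxy)phenyl]-3-[2,3,4-tris(methoxymethoxy)-6-(oxan-2-yloxy)phenyl]propane-1,3-dione (racemic) | O=C(CC(=O)c1c(OC2CCCCO2)cc(OCOC)c(OCOC)c1OCOC)c1ccc(OCc2ccccc2)c(OCc2ccccc2)c1 | intermediate
10 | 1-[3,4-bis(benzyloxy)phenyl]-3-[6-hydroxy-2,3,4-tris(methoxymethoxy)phenyl]propane-1,3-dione | O=C(CC(=O)c1c(O)cc(OCOC)c(OCOC)c1OCOC)c1ccc(OCc2ccccc2)c(OCc2ccccc2)c1 | intermediate (not isolated)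
11 | 2-[3,4-bis(benzyloxy)phenyl]-5,6,7-tris(methoxymethoxy)-4H-chromen-4-one | O=c1cc(-c2ccc(OCc3ccccc3)c(OCc3ccccc3)c2)oc2cc(OCOC)c(OCOC)c(OCOC)c12 | intermediate (not isolated)
12 | 2-[3,4-bis(benzyloxy)phenyl]-5,6,7-trihydroxy-4H-chromen-4-one | O=c1cc(-c2ccc(OCc3ccccc3)c(OCc3ccccc3)c2)oc2cc(O)c(O)c(O)c12 | intermediate
13 | sulfuryl fluoride | O=S(=O)(F)F | starting material
14 | 2-[3,4-bis(benzyloxy)phenyl]-5,6-dihydroxy-4-oxo-4H-chromen-7-yl sulfurofluoridate | O=c1cc(-c2ccc(OCc3ccccc3)c(OCc3ccccc3)c2)oc2cc(OS(=O)(=O)F)c(O)c(O)c12 | intermediate (not isolated)
15 | 3',4'-bis(benzyloxy)-5-hydroxyflavone 6,7-cyclic sulfate (6-[3,4-bis(benzyloxy)phenyl]-9-hydroxy-8H-[1,3,2]dioxathiolo[4,5-g]chromen-8-one 2,2-dioxide) | O=c1cc(-c2ccc(OCc3ccccc3)c(OCc3ccccc3)c2)oc2cc3OS(=O)(=O)Oc3c(O)c12 | intermediate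
16 | sodium 2-[3,4-bis(benzyloxy)phenyl]-5,7-dihydroxy-4-oxo-4H-chromen-6-yl sulfate | O=c1cc(-c2ccc(OCc3ccccc3)c(OCc3ccccc3)c2)oc2cc(O)c(OS(=O)(=O)[O-])c(O)c12.[Na+] | intermediate
17 | sodium 2-(3,4-dihydroxyphenyl)-5,7-dihydroxy-4-oxo-4H-chromen-6-yl sulfate | O=c1cc(-c2ccc(O)c(O)c2)oc2cc(O)c(OS(=O)(=O)[O-])c(O)c12.[Na+] | intermediate (not isolated)
18 | 2-(3,4-dihydroxyphenyl)-5,7-dihydroxy-4-oxo-4H-chromen-6-yl hydrogen sulfate | O=c1cc(-c2ccc(O)c(O)c2)oc2cc(O)c(OS(=O)(=O)O)c(O)c12 | target

## Step count and least certain steps

Total step count: 9. Longest linear sequence: 9 steps, from 1 to 18; 8 and 13 are purchased.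

Step 7 (key step). The most likely failure is over-reaction at sulfur. A phenoxide of unreacted 12 could attack the strained product and link two molecules through a sulfate, or a second equivalent of 13 could sulfonylate O5. Air oxidation of the triol anion and hydrolysis of the product during isolation are further risks. The cause is that the product is itself a strong electrophile at sulfur while phenoxide is still present. The fallback uses known chemistry and gives up the cyclic sulfate. It sets out from 12, where the most acidic hydroxyl is alkylated selectively with benzyl bromide (1.05 equiv) and K2CO3 in DMF under argon to give 7-(benzyloxy)-2-[3,4-bis(benzyloxy)phenyl]-5,6-dihydroxy-4H-chromen-4-one F1. The chelated 5-hydroxyl is unreactive, so sulfation with SO3·pyridine in pyridine, followed by NaHCO3, should give sodium 7-(benzyloxy)-2-[3,4-bis(benzyloxy)phenyl]-5-hydroxy-4-oxo-4H-chromen-6-yl sulfate F2. Hydrogenolysis of its three benzyl ethers under the conditions of step 9 returns to the route at 17; steps 7 and 8 are bypassed.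

Step 8. The most likely failure is cleavage of the wrong S–O bond, which would leave sulfur on O7. Ionisation of the 5-hydroxyl under base could narrow the gap in leaving-group ability between the 7- and 6-phenoxides. Attack of hydroxide on the pyranone is a lesser risk. The fallback removes the choice by capping O7 before sulfur is introduced, with a group that can be taken off without touching ring B. It sets out from 12: allyl bromide and K2CO3 give 2-[3,4-bis(benzyloxy)phenyl]-5,6-dihydroxy-7-(prop-2-en-1-yloxy)-4H-chromen-4-one F3. Sulfation with SO3·pyridine and NaHCO3 gives sodium 2-[3,4-bis(benzyloxy)phenyl]-5-hydroxy-4-oxo-7-(prop-2-en-1-yloxy)-4H-chromen-6-yl sulfate F4. Allyl transfer to morpholine with Pd(PPh3)4 (zerovalent palladium) in THF–MeOH then frees O7 and returns to the route at 16.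

Step 6. The most likely failure is loss of orientation. If the MOM group on the future O5 is cleaved before the hemiketal has dehydrated, the diketone can close on the other ortho oxygen and drift towards the 5,7,8 pattern. Substitution at C8 by formaldehyde equivalents released from the MOM groups is a second risk. The fallback sets out from 9 and separates the three events into isolated operations. PPTS in MeOH at rt removes only the oxanyl acetal, and 10 is isolated. Ring closure and dehydration are then run with catalytic TsOH in dry toluene over 4 Å molecular sieves, where MOM ethers cannot solvolyse, and 11 is isolated. The MOM groups are finally cleaved on the finished flavone, which can no longer reopen, with HCl in MeOH in the presence of a thiol scavenger, returning to the route at 12. This fallback makes no new compound (F0).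

Step 4. The most likely failure is proton transfer from the acetyl group of the amide to the doubly flanked, strongly basic aryllithium, which would return 5 in place of the addition product. The fallback changes the carbon electrophile and the bond-forming logic. It sets out from 5 (through 6): a DMF quench gives 2,3,4-tris(methoxymethoxy)-6-(oxan-2-yloxy)benzaldehyde F5. Aldol addition of the lithium enolate of commercial 1-[3,4-bis(benzyloxy)phenyl]ethanone (LiN(iPr)2, THF, −78 °C, cold quench) gives 1-[3,4-bis(benzyloxy)phenyl]-3-hydroxy-3-[2,3,4-tris(methoxymethoxy)-6-(oxan-2-yloxy)phenyl]propan-1-one F6 as a mixture of diastereomers. Dess–Martin oxidation buffered with NaHCO3 then returns to the route at 9; steps 4 and 5 are bypassed.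

Step 9. The most likely failure is loss of the sulfate by solvolysis through traces of acid carried by the catalyst. Slow turnover of the anionic, strongly adsorbed substrate would lengthen the reaction and invite partial saturation of C2=C3. The fallback changes the order of events so that no sulfate monoester is present during hydrogenolysis. It sets out from 15: hydrogenolysis of the neutral diester (Pd(OH)2/C, H2, 1 atm, dry EtOAc–THF) should give 3',4',5-trihydroxyflavone 6,7-cyclic sulfate F7. Opening with NaOH (1.0 equiv) in THF–H2O at 0 °C, as in step 8, then returns to the route at 17.

## Further compounds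

F1 | step 7 | 7-(benzyloxy)-2-[3,4-bis(benzyloxy)phenyl]-5,6-dihydroxy-4H-chromen-4-one | O=c1cc(-c2ccc(OCc3ccccc3)c(OCc3ccccc3)c2)oc2cc(OCc3ccccc3)c(O)c(O)c12
F2 | step 7 | sodium 7-(benzyloxy)-2-[3,4-bis(benzyloxy)phenyl]-5-hydroxy-4-oxo-4H-chromen-6-yl sulfate | O=c1cc(-c2ccc(OCc3ccccc3)c(OCc3ccccc3)c2)oc2cc(OCc3ccccc3)c(OS(=O)(=O)[O-])c(O)c12.[Na+]
F3 | step 8 | 2-[3,4-bis(benzyloxy)phenyl]-5,6-dihydroxy-7-(prop-2-en-1-yloxy)-4H-chromen-4-one | C=CCOc1cc2oc(-c3ccc(OCc4ccccc4)c(OCc4ccccc4)c3)cc(=O)c2c(O)c1O
F4 | step 8 | sodium 2-[3,4-bis(benzyloxy)phenyl]-5-hydroxy-4-oxo-7-(prop-2-en-1-yloxy)-4H-chromen-6-yl sulfate | C=CCOc1cc2oc(-c3ccc(OCc4ccccc4)c(OCc4ccccc4)c3)cc(=O)c2c(O)c1OS(=O)(=O)[O-].[Na+]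
F0 | step 6 | none | none
F5 | step 4 | 2,3,4-tris(methoxymethoxy)-6-(oxan-2-yloxy)benzaldehyde (racemic) | O=Cc1c(OC2CCCCO2)cc(OCOC)c(OCOC)c1OCOC
F6 | step 4 | 1-[3,4-bis(benzyloxy)phenyl]-3-hydroxy-3-[2,3,4-tris(methoxymethoxy)-6-(oxan-2-yloxy)phenyl]propan-1-one (mixture of diastereomers) | O=C(CC(O)c1c(OC2CCCCO2)cc(OCOC)c(OCOC)c1OCOC)c1ccc(OCc2ccccc2)c(OCc2ccccc2)c1
F7 | step 9 | 3',4',5-trihydroxyflavone 6,7-cyclic sulfate (6-(3,4-dihydroxyphenyl)-9-hydroxy-8H-[1,3,2]dioxathiolo[4,5-g]chromen-8-one 2,2-dioxide) | O=c1cc(-c2ccc(O)c(O)c2)oc2cc3OS(=O)(=O)Oc3c(O)c12
A1 | alternative 1 | 1-[2,4-bis(benzyloxy)-6-hydroxy-3-(methoxymethoxy)phenyl]-3-[3,4-bis(benzyloxy)phenyl]prop-2-yn-1-one | O=C(C#Cc1ccc(OCc2ccccc2)c(OCc2ccccc2)c1)c1c(O)cc(OCc2ccccc2)c(OCOC)c1OCc1ccccc1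
A2 | alternative 1 | 3,5-bis(benzyloxy)-4-(methoxymethoxy)-2-(trimethylsilyl)phenyl trifluoromethanesulfonate | C[Si](C)(C)c1c(OS(=O)(=O)C(F)(F)F)cc(OCc2ccccc2)c(OCOC)c1OCc1ccccc1
A3 | alternative 1 | 3-[3,4-bis(benzyloxy)phenyl]prop-2-ynoic acid | OC(=O)C#Cc1ccc(OCc2ccccc2)c(OCc2ccccc2)c1
A4 | alternative 2 | 2-[3,4-bis(benzyloxy)phenyl]-5,7-dihydroxy-6-(methoxymethoxy)-4H-chromen-4-one | O=c1cc(-c2ccc(OCc3ccccc3)c(OCc3ccccc3)c2)oc2cc(O)c(OCOC)c(O)c12
A5 | alternative 2 | methyl 4-{6-[3,4-bis(benzyloxy)phenyl]-4-oxo-4H-pyran-2-yl}-2-(methoxymethoxy)-3-oxobutanoate (racemic) | COC(=O)C(OCOC)C(=O)Cc1cc(=O)cc(-c2ccc(OCc3ccccc3)c(OCc3ccccc3)c2)o1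
A6 | alternative 3 | 5,7-bis(benzyloxy)-2-[3,4-bis(benzyloxy)phenyl]-6-(methoxymethoxy)-4H-chromen-4-one | O=c1cc(-c2ccc(OCc3ccccc3)c(OCc3ccccc3)c2)oc2cc(OCc3ccccc3)c(OCOC)c(OCc3ccccc3)c12
A7 | alternative 3 | 3,5-bis(benzyloxy)-4-(methoxymethoxy)-2-[(triphenylphosphoranylidene)acetyl]phenyl 3,4-bis(benzyloxy)benzoate | O=C(Oc1cc(OCc2ccccc2)c(OCOC)c(OCc2ccccc2)c1C(=O)C=P(c1ccccc1)(c1ccccc1)c1ccccc1)c1ccc(OCc2ccccc2)c(OCc2ccccc2)c1
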